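The constants are hidden, but the zeta readings give a time. In zeta, with equal charges, every second reagent consumed removes one molecule from the pool of starting material plus open intermediate, so c(second reagent) equals that pool, apart from a trace of trapped intermediate. If both steps run at similar constants, that is simple second-order decay. Side product plus target at 0.417 min then give a pairing time, the half-life at the charged amount, of 0.246 min, and the reading at 0.833 min gives 0.232 min.

| setting | theta | zeta | epsilon | beta | amber | ochre | violet | blue |
|---|---|---|---|---|---|---|---|---|
| starting material | 1 mM | 1 mM | 1 mM | 1 mM | 1.0 mM (fed, over 3.0 min) | 1.0 mM | 1.0 mM | 1.0 mM |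
| coupling partner | 0.95 equiv | 0.95 equiv | 0.95 equiv | 0.95 equiv | 0.950 equiv | 0.950 equiv | 0.950 equiv | 0.950 equiv |
| second reagent | 1 equiv | 1 equiv | 1 equiv | 0.50 equiv | 1.00 equiv | 1.00 equiv (fed, over 3.0 min) | 1.00 equiv | 1.00 equiv (fed, over 3.0 min) |
| capture agent | 0.020 mM | 0.010 mM | 0.040 mM | 0.020 mM | 0.0200 mM | 0.0200 mM | 0.0200 mM | 0.0200 mM |
| temperature | 45 °C | 60 °C | 45 °C | 60 °C | 60 °C |  |  | 60 °C |
| remark | run made earlier | run made earlier | run made earlier | run made earlier | all else is in the flask from the start; the feed brings no volume worth counting | the addition at 40 °C, then warmed to 60 °C; the feed brings no volume worth counting | everything together at the start at 40 °C, warmed to 60 °C at 3.0 min | all else is in the flask from the start; the feed brings no volume worth counting |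
| time |  |  |  |  | 5.0 min | 5.0 min | 5.0 min | 5.0 min |

| run | time / min | side product / % | target / % |
|---|---|---|---|
| theta | 0.500 | 45.0 | 7.4 |
| theta | 2.00 | 60.0 | 21.7 |
| theta | 3.00 | 61.4 | 26.3 |
| theta | 4.00 | 61.3 | 27.8 |
| theta | 6.00 | 61.3 | 31.2 |
| zeta | 0.417 | 49.9 | 13.0 |
| zeta | 0.833 | 56.1 | 22.1 |
| zeta | 1.33 | 57.9 | 27.1 |
| zeta | 2.50 | 59.4 | 33.0 |
| zeta | 5.00 | 58.2 | 36.6 |
| epsilon | 2.00 | 60.3 | 21.7 |
| epsilon | 4.00 | 61.7 | 29.0 |
| epsilon | 6.00 | 60.8 | 32.4 |
| epsilon | 8.00 | 61.9 | 32.4 |
| epsilon | 10.0 | 62.0 | 34.2 |
| beta | 0.417 | 28.4 | 8.5 |
| beta | 0.833 | 32.9 | 12.7 |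
| beta | 1.33 | 32.7 | 15.6 |
| beta | 2.50 | 33.8 | 17.1 |
| beta | 5.00 | 33.8 | 16.3 |

(each reading ± 0.5 percentage points)

* the flask that comes out highest in amount of side product, in percent of the starting material charged; "all alike" if 1.5 percentage points covers them all (amber / ochre / violet / blue / all alike)
* amount of side product at the end, in percent of the starting material charged, amber
* amount of side product at the end, in percent of the starting material charged, ochre
* amount of side product at the end, in percent of the starting material charged, violet
* amount of side product at the end, in percent of the starting material charged, blue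

The bench rule says a slow feed keeps a reagent low, and here 3.0 min is far longer than the pairing time, so in blue the feed is consumed about as it enters (a quasi-steady state). Early in the feed, with the pool near the whole charge, I reckon c(second reagent) near 0.0820 mM, the opening level. The rule has a border, though: the pool shrinks as the feed proceeds. By the same balance, pool and second reagent come level at the end of the feed, apart from the trace of trapped intermediate, and there I reckon the square root of pairing time over feed time, as a share of the charge, which I call the end-of-feed level: 28.6%.

The last zeta reading gives odds of side product against the rest of 1.39. Scaling them by the opening and end-of-feed levels, each as a share of the charge, gives a rough estimate of mine for side product in blue, between 10.2% and 28.5%.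

The forecast says violet comes highest, with amber 53%, ochre 40%, violet 62% and blue 32% (range 26% to 37%); of blue it says “Blue starves second reagent while starting material converts”. Its blue value stands higher than the top of my estimate.

The flasks give amber 55.5%, ochre 38.7%, violet 62.7% and blue 24.4%, so violet is highest. Blue's mean c(second reagent) over the feed was 0.118 mM, above the opening level and below the end-of-feed level of 0.286 mM.

    starting material + coupling partner → open intermediate (k = 34.0 M⁻¹ s⁻¹, Ea = 46.0 kJ mol⁻¹)
    starting material + second reagent → side product (k = 67.0 M⁻¹ s⁻¹, Ea = 35.0 kJ mol⁻¹)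
    open intermediate + capture agent → trapped intermediate (k = 4.00 M⁻¹ s⁻¹, Ea = 54.0 kJ mol⁻¹)
    second reagent + open intermediate → target (k = 73.0 M⁻¹ s⁻¹, Ea = 37.0 kJ mol⁻¹)
    (constants at 60 °C)

In the neighbour of blue charged with 4.0 mM of starting material, I take the pairing time to shorten with the charge, so the end-of-feed level becomes 14.3%, half of blue's. Taking side product in proportion to that level gives 12.2%, and the computed side product of that neighbour is 11.7%.

(The data are simulated for an exercise; scatter was added.)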